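**Plan**

- Retrosynthesis cuts, in order: the four O-acetyl masks; the two aryl–CH2 bonds at C3 and C5 of ring B, both in one twofold Stille disconnection; the aryl–C(=O) bond at C1' of ring A (Friedel–Crafts); and the two C–Br bonds.
- Forward, no ring is formed: phloretic acid 1 is dibrominated to 2, which acylates phloroglucinol 3 to give the C6–C3–C6 chain 4; peracetylation gives 5, twofold coupling with prenylstannane 6 gives 7, and deacetylation gives target 8.
- Enabling feature: C3 and C5 of ring B are the two carbons ortho to the C4 hydroxyl, and the para carbon carries the propanoyl chain. Phenol bromination therefore marks exactly these two atoms before the far more nucleophilic phloroglucinol ring A exists, and the C–Br bonds then fix where the prenyl groups go.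
- Stereochemistry: the target has no stereocentre, and each prenyl alkene bears two identical methyl groups. Only linear versus branched allyl transfer must be controlled.

Key step: step 4

Assumption: unprimed locants (3, 4, 5) refer to ring B, the ring of the arylpropanoyl unit, and primed locants (2', 4', 6') to ring A, the phloroglucinol ring, as usual for dihydrochalcones.

**Route**

Step 1
Reactants: 1 3-(4-hydroxyphenyl)propanoic acid (phloretic acid)
Product: 2 3-(3,5-dibromo-4-hydroxyphenyl)propanoic acid
Conditions: Br2 (2.1 equiv), AcOH, rt
Reagents that add atoms: bromine, BrBr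
Why: Electrophilic aromatic bromination, in which the hydroxyl directs to its two equivalent ortho carbons (the para carbon is blocked by the side chain), so two equivalents of bromine should give the symmetrical 3,5-dibromide.

Step 2
Reactants: 2 3-(3,5-dibromo-4-hydroxyphenyl)propanoic acid; 3 phloroglucinol (benzene-1,3,5-triol)
Product: 4 3-(3,5-dibromo-4-hydroxyphenyl)-1-(2,4,6-trihydroxyphenyl)propan-1-one (3,5-dibromo-4,2',4',6'-tetrahydroxydihydrochalcone)
Conditions: BF3·OEt2 (neat, Lewis acid and solvent), 85 °C; then H2O
Reagents that add atoms: none
Why: Friedel–Crafts acylation, in which BF3 activates the carboxylic acid toward C-acylation of phloroglucinol (three equivalent ring carbons), and the reaction should stop at the mono-ketone because the new acyl group deactivates ring A while the dibrominated ring B is too electron-poor to compete.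

Step 3
Reactants: 4 3,5-dibromo-4,2',4',6'-tetrahydroxydihydrochalcone
Product: 5 3,5-dibromo-4,2',4',6'-tetraacetoxydihydrochalcone (2-[3-(4-acetoxy-3,5-dibromophenyl)propanoyl]benzene-1,3,5-triyl triacetate)
Conditions: Ac2O, pyridine, DMAP (cat.), rt
Reagents that add atoms: acetic anhydride, CC(=O)OC(C)=O
Why: DMAP-catalysed O-acetylation (nucleophilic acyl transfer) should esterify all four phenols, including the two hydrogen-bonded to the ketone and the hindered one between the bromines, giving a mask that is later removed with base and not with acid.

Step 4
Reactants: 5 3,5-dibromo-4,2',4',6'-tetraacetoxydihydrochalcone; 6 tributyl(3-methylbut-2-en-1-yl)stannane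
Product: 7 4,2',4',6'-tetraacetoxy-3,5-diprenyldihydrochalcone (2-{3-[4-acetoxy-3,5-bis(3-methylbut-2-en-1-yl)phenyl]propanoyl}benzene-1,3,5-triyl triacetate)
Conditions: Pd(PPh3)4 (10 mol %), 6 (3 equiv), DMF, 100 °C, degassed
Reagents that add atoms: none
Why: Stille cross-coupling, in which zerovalent palladium inserts into each aryl C–Br bond of 5, the prenyl group passes from tin to the resulting arylpalladium bromide (divalent palladium), and reductive elimination forms the aryl–CH2 bond and returns the catalyst, the cycle running twice to make the C3–CH2 and C5–CH2 bonds. The closest known reaction type is the Pd(PPh3)4-catalysed coupling of aryl bromides with tributyl(prenyl)stannane, an established way to place linear prenyl groups on arenes. No ring is closed and no stereocentre is created. The selectivity needed is linear rather than 1,1-dimethylallyl transfer at both sites; under triphenylphosphine ligation the aryl group should be delivered to the unsubstituted CH2 terminus of the allyl fragment, and the ortho acetoxy group further disfavours a quaternary benzylic carbon. Site selectivity is secured by the substrate, because its only carbon–halogen bonds are the two symmetry-equivalent bromides flanking the ring B acetate, and the aryl acetates and the ketone are inert to zerovalent palladium and to the neutral stannane. Capping all four phenols removes acidic O–H groups that could protonate the allylstannane or deactivate the bromides as phenoxides.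

Step 5
Reactants: 7 4,2',4',6'-tetraacetoxy-3,5-diprenyldihydrochalcone
Product: 8 4,2',4',6'-tetrahydroxy-3,5-diprenyldihydrochalcone
Conditions: K2CO3, MeOH, 0 °C to rt, Ar; then cold 1 M HCl to pH 5
Reagents that add atoms: none
Why: Base-promoted transesterification (methanolysis) of the four aryl acetates should proceed at or below room temperature without touching the ketone or the trisubstituted alkenes, and the absence of strong acid avoids cyclisation of the ortho-prenylphenol to a chroman.

**Compound list**

1 | 3-(4-hydroxyphenyl)propanoic acid (phloretic acid) | OC(=O)CCc1ccc(O)cc1 | starting material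
2 | 3-(3,5-dibromo-4-hydroxyphenyl)propanoic acid | OC(=O)CCc1cc(Br)c(O)c(Br)c1 | intermediate
3 | phloroglucinol (benzene-1,3,5-triol) | Oc1cc(O)cc(O)c1 | starting material
4 | 3-(3,5-dibromo-4-hydroxyphenyl)-1-(2,4,6-trihydroxyphenyl)propan-1-one (3,5-dibromo-4,2',4',6'-tetrahydroxydihydrochalcone) | O=C(CCc1cc(Br)c(O)c(Br)c1)c1c(O)cc(O)cc1O | intermediate
5 | 3,5-dibromo-4,2',4',6'-tetraacetoxydihydrochalcone | CC(=O)Oc1cc(OC(C)=O)c(C(=O)CCc2cc(Br)c(OC(C)=O)c(Br)c2)c(OC(C)=O)c1 | intermediate
6 | tributyl(3-methylbut-2-en-1-yl)stannane | CCCC[Sn](CCCC)(CCCC)CC=C(C)C | starting material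
7 | 4,2',4',6'-tetraacetoxy-3,5-diprenyldihydrochalcone | CC(=O)Oc1cc(OC(C)=O)c(C(=O)CCc2cc(CC=C(C)C)c(OC(C)=O)c(CC=C(C)C)c2)c(OC(C)=O)c1 | intermediate
8 | 4,2',4',6'-tetrahydroxy-3,5-diprenyldihydrochalcone | CC(C)=CCc1cc(CCC(=O)c2c(O)cc(O)cc2O)cc(CC=C(C)C)c1O | target

**Step count and risks**

Total step count: 5. Longest linear sequence: 5 steps (1 → 2 → 4 → 5 → 7 → 8); phloroglucinol 3 and stannane 6 enter as purchased partners.

The three steps most likely to fail:

Step 4. The allyl transfer may lose its linear preference and bond through the dimethyl-substituted terminus. The second coupling may also stall, bromine may be lost reductively, or a palladium hydride may move the new double bond into conjugation with ring B. The fallback leaves the route at 5 and runs the same twofold Stille coupling with allyltributylstannane (Pd(PPh3)4, DMF, 90 °C), whose two allyl termini are identical, so no regiochemical question arises. This should give 3,5-diallyl-4,2',4',6'-tetraacetoxydihydrochalcone F1. Twofold olefin cross-metathesis of F1 with excess 2-methylbut-2-ene (second-generation Grubbs catalyst, CH2Cl2, 40 °C, sealed tube) should then exchange each terminal CH2 for an isopropylidene group with loss of propene, returning to the route at 7.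

Step 2. At 85 °C in a strong Lewis acid the ortho-bromophenol ring may be protonated at its bromine-bearing carbons and pass bromine to the much more nucleophilic phloroglucinol, causing scrambling and debromination. O-acylation or a second acylation may also compete. The fallback is a Houben–Hoesch ketone synthesis at 0 °C, setting out from 2. Acid 2 is converted into 3-(3,5-dibromo-4-hydroxyphenyl)propanamide F2 (EDC·HCl, HOBt, NH4Cl, i-Pr2NEt, DMF). The amide is dehydrated to 3-(3,5-dibromo-4-hydroxyphenyl)propanenitrile F3 (trifluoroacetic anhydride, pyridine, 0 °C; then NaHCO3 in aqueous methanol to cleave any phenyl trifluoroacetate). Nitrile F3 and phloroglucinol 3 with ZnCl2 and dry HCl in Et2O at 0 °C should deposit 3-(3,5-dibromo-4-hydroxyphenyl)-1-(2,4,6-trihydroxyphenyl)propan-1-iminium chloride F4. Warming F4 in water hydrolyses it to ketone 4, where the route is rejoined.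

Step 5. Before methanolysis is complete, carbonate may enolise the ketone and trigger C-acyl transfer from an ortho acetate (a Baker–Venkataraman-type rearrangement), and the electron-rich polyphenolate may be oxidised by traces of air. The fallback replaces the ester masks by silyl ethers that come off without base, setting out from 4. Silylation (TBSOTf, 2,6-lutidine, CH2Cl2, 0 °C to rt) should give 3,5-dibromo-4,2',4',6'-tetrakis(tert-butyldimethylsilyloxy)dihydrochalcone F5. The same twofold Stille coupling with 6 (Pd(PPh3)4, toluene, 110 °C) should give 3,5-diprenyl-4,2',4',6'-tetrakis(tert-butyldimethylsilyloxy)dihydrochalcone F6. Fluoride buffered with acetic acid (Bu4NF, AcOH, THF, 0 °C) then removes the four silyl groups and returns to the route at target 8.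

**Further compounds**

F1 | step 4 | 3,5-diallyl-4,2',4',6'-tetraacetoxydihydrochalcone | CC(=O)Oc1cc(OC(C)=O)c(C(=O)CCc2cc(CC=C)c(OC(C)=O)c(CC=C)c2)c(OC(C)=O)c1
F2 | step 2 | 3-(3,5-dibromo-4-hydroxyphenyl)propanamide | NC(=O)CCc1cc(Br)c(O)c(Br)c1
F3 | step 2 | 3-(3,5-dibromo-4-hydroxyphenyl)propanenitrile | N#CCCc1cc(Br)c(O)c(Br)c1
F4 | step 2 | 3-(3,5-dibromo-4-hydroxyphenyl)-1-(2,4,6-trihydroxyphenyl)propan-1-iminium chloride | [NH2+]=C(CCc1cc(Br)c(O)c(Br)c1)c1c(O)cc(O)cc1O.[Cl-]
F5 | step 5 | 3,5-dibromo-4,2',4',6'-tetrakis(tert-butyldimethylsilyloxy)dihydrochalcone | CC(C)(C)[Si](C)(C)Oc1cc(O[Si](C)(C)C(C)(C)C)c(C(=O)CCc2cc(Br)c(O[Si](C)(C)C(C)(C)C)c(Br)c2)c(O[Si](C)(C)C(C)(C)C)c1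
F6 | step 5 | 3,5-diprenyl-4,2',4',6'-tetrakis(tert-butyldimethylsilyloxy)dihydrochalcone | CC(C)(C)[Si](C)(C)Oc1cc(O[Si](C)(C)C(C)(C)C)c(C(=O)CCc2cc(CC=C(C)C)c(O[Si](C)(C)C(C)(C)C)c(CC=C(C)C)c2)c(O[Si](C)(C)C(C)(C)C)c1
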